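Amounts first: the earlier cedar run charged 0.90 M substrate against 2.7 M coupling partner, and the new flask charges 1.8 M against 2.70 M.

- cedar: substrate 0.90 M; coupling partner 2.7 M; run made earlier
- flask: substrate 1.8 M; coupling partner 2.70 M; time 40 min

- cedar (time / min: substrate / %, bis adduct / %, mono adduct / %): 0.667: 96.3, 0, 4.9; 2.00: 84.8, 0.2, 14.0; 4.00: 72.6, 2.9, 24.0; 6.00: 63.2, 4.0, 31.1; 8.00: 56.0, 7.3, 35.6

(standard deviation of a reading: 1 percentage point)

- a reading or a percentage of bis adduct counts all its forms, free or not
- what has gone from substrate into another species counts as reacted, even if it can come back
- a reading of substrate is of its free form alone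

* how much of the substrate has reacted by 40 min
* how much bis adduct there is at 40 min, in percent of the substrate charged
* how much mono adduct there is at 40 min, in percent of the substrate charged
* amount of bis adduct if the flask were left three thousand times as long, in percent of the substrate charged

1. My decision was whether this flask needed more coupling partner before a reading at 40 min.

2. I wrote A for free substrate, B for coupling partner, and Ac and Bc for their charges. I assumed dA/dt = −k·A·B. Over a slice of time Δt with mean partner B̄, this gives ln(A before/A after) = k·B̄·Δt, a pseudo-first-order decay.

3. At 8.00 min the cedar run read 56.0% substrate and 7.3% bis adduct. I counted one partner for each substrate reacted and another for each bis adduct, and halfway to that use B̄ in the cedar run was about 2.47 M. I read the substrate rate constant, k, the fall in ln A per molar minute of partner, as 0.0294 M⁻¹ min⁻¹.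

4. The same reading gave s, the partner used per substrate reacted, as 1.17. Holding s, with c = Bc − s·Ac = 0.601 M, the rate integrates in closed form: ln[(B/Bc)(Ac/A)] = k·c·t.

5. My reckoning for this flask at 40 min left 17.8% substrate and 0.976 M partner, so I added no partner.

6. The forecast gave 80% reacted, 32% bis adduct, 47% mono adduct and 57% bis adduct ever. My conversion, 82.2%, stood higher than its figure. It cautioned: “Reversibility or binding is not shown by one run”.

7. The flask gave 84.1% reacted, 30.3% bis adduct, 44.8% mono adduct and 57.8% bis adduct ever, so the forecast held. The flask's bis adduct figure counts each idle adduct as one bis adduct, while the 17.4% told for idle adduct itself counts each as two.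

    substrate + coupling partner → mono adduct (k = 0.0290 M⁻¹ min⁻¹)
    coupling partner + bis adduct → tris adduct (k = 7.40 × 10⁻⁴ M⁻¹ min⁻¹)
    coupling partner + mono adduct → bis adduct (k = 0.0150 M⁻¹ min⁻¹)
    substrate + bis adduct ⇌ idle adduct, settled at all times (K = 1.40 M⁻¹)

I used k again on this flask from 20.0 min to 40.0 min. Substrate began at 30.1%, and partner fell from 46.9% to 29.1% of its charge, so B̄ was 1.03 M. The rule gave 16.5% substrate, and the flask held 15.9%. The neighbouring flask had the same charges and was read at 60.0 min. With partner falling to 20.0% of its charge, the rule carried substrate from 15.9% to 10.8%, and that flask held 11.1%.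

All runs come from a simulation for an exercise; the scatter is artificial.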